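**Plan**

- Cuts: (a) the lactone C3–CH2 bond to ring C (conjugate arylation of an α-methylene lactone by an aryl boronate); (b) O1–C2 of the dihydrobenzofuran; (c) in each 1,2-diaryl-C3 arm, the bond between the aryl-bearing carbon and the oxygenated benzylic carbon (aldol); (d) lactone ring B back to a ring D aldehyde and dimethyl succinate (Stobbe).
- Enabling feature: C2 of the dihydrobenzofuran is a benzylic ether carbon para to the phenolic oxygen of ring E, so it can be formed from a para-quinone methide that the ortho phenol of ring C captures.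
- Forward, fragment 1: aldol, diol 14, furan ring closure (step 9), boronate 18. Fragment 2: aldol, acetonide, aldehyde, lactone ring B, α-methylene lactone 39.
- Union in step 24, then the ketone oxidation level is set and the benzyl ethers are removed.
- Stereochemistry: benzofuran C3 from the (S)-oxazolidinone aldol; C2 from C3 under thermodynamic control in the ring closure; ketol carbon from the (R)-oxazolidinone aldol; lactone C4 from rhodium/Et-DuPhos hydrogenation; lactone C3 by base equilibration to trans.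

Key step: step 9

Remark: ring A = guaiacyl ring of the aryl ketone, B = lactone, C = benzo ring of the dihydrobenzofuran, D = aryl ring carrying the ketol arm, E = guaiacyl ring on C2 of the dihydrobenzofuran.

Abbreviations: TBS = tert-butyldimethylsilyl; Bn = benzyl; Bpin = 4,4,5,5-tetramethyl-1,3,2-dioxaborolan-2-yl; Diox = (4R,5S)-4-[4-(benzyloxy)-3-methoxyphenyl]-2,2-dimethyl-1,3-dioxan-5-yl; ArD = 4-(benzyloxy)-3-Diox-5-methoxyphenyl; Bf = (2S,3R)-2-[4-(benzyloxy)-3-methoxyphenyl]-3-(hydroxymethyl)-7-methoxy-2,3-dihydro-1-benzofuran-5-yl.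

Assumption: the aldol adducts are drawn as the expected syn isomers. The carbinol centre of 12–14 is erased in step 9 and that of 28–42 is oxidised in step 26, so minor anti isomers converge on the same products.

**Fragment 1 (rings C and E)**

Step 1
Reactants: 1 5-bromo-2-hydroxy-3-methoxybenzaldehyde
Product: 2 5-bromo-3-methoxy-2-(TBS-oxy)benzaldehyde
Conditions: TBSCl, imidazole, DMF, rt
Reagents that add atoms: tert-butyldimethylsilyl chloride, C[Si](C)(Cl)C(C)(C)C
Why: Imidazole-mediated silylation of the phenol gives a silyl ether that should survive the homologation, the aldol and the hydride reduction, yet leaves with fluoride without touching the aryl bromide.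

Step 2
Reactants: 2 5-bromo-3-methoxy-2-(TBS-oxy)benzaldehyde
Product: 3 tert-butyl[4-bromo-2-methoxy-6-(2-methoxyethenyl)phenoxy]dimethylsilane (E/Z mixture)
Conditions: MeOCH2PPh3Cl, NaN(SiMe3)2, THF, 0 °C to rt
Reagents that add atoms: (methoxymethyl)triphenylphosphonium chloride, COC[P+](c1ccccc1)(c1ccccc1)c1ccccc1.[Cl-]
Why: Wittig methoxymethylenation of the aromatic aldehyde adds the one carbon needed for the arylacetic acid, and the non-nucleophilic amide base used to form the ylide should spare the aryl silyl ether.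

Step 3
Reactants: 3 tert-butyl[4-bromo-2-methoxy-6-(2-methoxyethenyl)phenoxy]dimethylsilane
Product: 5 2-[5-bromo-3-methoxy-2-(TBS-oxy)phenyl]acetic acid, via arylacetaldehyde 4 (not isolated)
Conditions: 2 M HCl, THF, rt; then NaClO2, NaH2PO4, 2-methyl-2-butene, t-BuOH/H2O, 0 °C
Reagents that add atoms: water, O; sodium chlorite, [Na+].[O-]Cl=O
Why: Acid hydrolysis of the enol ether releases the arylacetaldehyde, which is oxidised without isolation by Pinnick oxidation so that it cannot self-condense; the hindered aryl silyl ether is expected to tolerate the brief dilute acid.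

Step 4
Reactants: 5 2-[5-bromo-3-methoxy-2-(TBS-oxy)phenyl]acetic acid; 6 (S)-4-benzyloxazolidin-2-one
Product: 8 (S)-4-benzyl-3-{2-[5-bromo-3-methoxy-2-(TBS-oxy)phenyl]acetyl}oxazolidin-2-one, via mixed pivalic anhydride 7 (not isolated)
Conditions: PivCl, Et3N, THF, −20 °C; then 6, LiCl, rt
Reagents that add atoms: none
Why: N-Acylation of the oxazolidinone through the mixed pivalic anhydride (Et3N/LiCl protocol) is a standard way to load an arylacetic acid onto the Evans auxiliary and forms no stereocentre.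

Step 5
Reactants: 9 vanillin (4-hydroxy-3-methoxybenzaldehyde)
Product: 10 3-methoxy-4-(TBS-oxy)benzaldehyde
Conditions: TBSCl, imidazole, DMF, rt
Reagents that add atoms: tert-butyldimethylsilyl chloride, C[Si](C)(Cl)C(C)(C)C
Why: Standard silylation of the phenol gives an aldehyde whose protecting group matches that on ring C, so both can be removed together in step 8.

Step 6
Reactants: 8 (S)-4-benzyl-3-{2-[5-bromo-3-methoxy-2-(TBS-oxy)phenyl]acetyl}oxazolidin-2-one; 10 3-methoxy-4-(TBS-oxy)benzaldehyde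
Product: 12 (S)-4-benzyl-3-{(2S,3S)-2-[5-bromo-3-methoxy-2-(TBS-oxy)phenyl]-3-hydroxy-3-[3-methoxy-4-(TBS-oxy)phenyl]propanoyl}oxazolidin-2-one, via Z-boron enolate 11 (not isolated)
Conditions: Bu2BOTf, i-Pr2NEt, CH2Cl2, 0 °C; then 10, −78 to 0 °C; then pH 7 buffer, MeOH, 30% H2O2, 0 °C
Reagents that add atoms: none
Why: Evans syn aldol reaction, in which the Z dibutylboron enolate 11 reacts through a chair Zimmerman–Traxler transition state on the face opposite the benzyl group of the (S)-auxiliary, which sets the aryl-bearing carbon as 2S (the future C3 of the dihydrobenzofuran) and the carbinol as 3S.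

Step 7
Reactants: 12 (S)-4-benzyl-3-{(2S,3S)-2-[5-bromo-3-methoxy-2-(TBS-oxy)phenyl]-3-hydroxy-3-[3-methoxy-4-(TBS-oxy)phenyl]propanoyl}oxazolidin-2-one
Product: 13 (1S,2R)-2-[5-bromo-3-methoxy-2-(TBS-oxy)phenyl]-1-[3-methoxy-4-(TBS-oxy)phenyl]propane-1,3-diol
Conditions: NaBH4, THF/H2O (4:1), 0 °C to rt
Reagents that add atoms: none
Why: Borohydride reduction of the N-acyl oxazolidinone in wet THF (reductive auxiliary cleavage) gives the primary alcohol and returns the auxiliary, and the aryl-bearing centre keeps its geometry (its descriptor changes from S to R only through the priority rules).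

Step 8
Reactants: 13 (1S,2R)-2-[5-bromo-3-methoxy-2-(TBS-oxy)phenyl]-1-[3-methoxy-4-(TBS-oxy)phenyl]propane-1,3-diol
Product: 14 (1S,2R)-2-(5-bromo-2-hydroxy-3-methoxyphenyl)-1-(4-hydroxy-3-methoxyphenyl)propane-1,3-diol
Conditions: Bu4NF, AcOH, THF, 0 °C
Reagents that add atoms: none
Why: Fluoride cleavage of the two aryl silyl ethers, buffered with acetic acid so that no phenoxide-driven chemistry starts early, frees both phenols needed for step 9 while the aryl bromide is untouched.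

Step 9
Reactants: 14 (1S,2R)-2-(5-bromo-2-hydroxy-3-methoxyphenyl)-1-(4-hydroxy-3-methoxyphenyl)propane-1,3-diol
Product: 16 4-[(2S,3R)-5-bromo-3-(hydroxymethyl)-7-methoxy-2,3-dihydro-1-benzofuran-2-yl]-2-methoxyphenol, via para-quinone methide 15 (not isolated)
Conditions: TsOH·H2O (10 mol%), MeCN, 0.02 M, rt
Reagents that add atoms: none
Why: Protonation of the benzylic hydroxyl and loss of water, pushed by the para phenol oxygen of ring E, gives the planar para-quinone methide 15, so the carbinol configuration of 14 (and of any anti epimer carried with it) is erased. The ring C phenol then adds to the methide carbon in an intramolecular oxa-1,6-conjugate addition that forms O1–C2 and rearomatises ring E; the closest known reaction type is the acid-mediated cyclisation of 2-(2-hydroxyaryl)-1-(4-hydroxyaryl)propane-1,3-diols to trans-phenylcoumarans. The dihydrofuran ring closes in the 5-exo-trig mode, the attacked carbon being exocyclic to the new ring. The new stereocentre C2 is controlled by the existing C3 centre: the aryl group settles anti to the hydroxymethyl group, and because the benzylic ether can re-ionise under the acid, any cis isomer returns to 15 and drains into the trans product. The step needs chemoselectivity between two oxygen nucleophiles and trans selectivity; the first is secured because attack by the primary hydroxyl would give a strained oxetane, the second by 1,2-induction under thermodynamic control, and high dilution suppresses intermolecular capture of 15.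

Step 10
Reactants: 16 4-[(2S,3R)-5-bromo-3-(hydroxymethyl)-7-methoxy-2,3-dihydro-1-benzofuran-2-yl]-2-methoxyphenol
Product: 17 {(2S,3R)-2-[4-(benzyloxy)-3-methoxyphenyl]-5-bromo-7-methoxy-2,3-dihydro-1-benzofuran-3-yl}methanol
Conditions: BnBr, K2CO3, acetone, 50 °C
Reagents that add atoms: benzyl bromide, BrCc1ccccc1
Why: Williamson etherification with K2CO3 deprotonates only the phenol, so the ring E oxygen is benzylated selectively while the primary alcohol stays free, and masking the phenol switches off further quinone methide formation at C2.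

Step 11
Reactants: 17 {(2S,3R)-2-[4-(benzyloxy)-3-methoxyphenyl]-5-bromo-7-methoxy-2,3-dihydro-1-benzofuran-3-yl}methanol
Product: 18 {(2S,3R)-2-[4-(benzyloxy)-3-methoxyphenyl]-7-methoxy-5-Bpin-2,3-dihydro-1-benzofuran-3-yl}methanol
Conditions: B2pin2, Pd(dppf)Cl2 (3 mol%), KOAc, 1,4-dioxane, 90 °C
Reagents that add atoms: bis(pinacolato)diboron, CC1(C)OB(OC1(C)C)B1OC(C)(C)C(C)(C)O1
Why: Miyaura borylation of the aryl bromide tolerates the free primary alcohol and the benzylic ether and gives the boronate needed for the conjugate arylation.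

**Fragment 2 (rings A, D and B)**

Step 12
Reactants: 1 5-bromo-2-hydroxy-3-methoxybenzaldehyde
Product: 19 2-(benzyloxy)-5-bromo-3-methoxybenzaldehyde
Conditions: BnBr, K2CO3, DMF, rt
Reagents that add atoms: benzyl bromide, BrCc1ccccc1
Why: Williamson benzylation of the phenol installs a protecting group that lasts until the final hydrogenolysis, as ring D requires.

Step 13
Reactants: 19 2-(benzyloxy)-5-bromo-3-methoxybenzaldehyde
Product: 20 2-(benzyloxy)-5-bromo-1-methoxy-3-(2-methoxyethenyl)benzene (E/Z mixture)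
Conditions: MeOCH2PPh3Cl, NaN(SiMe3)2, THF, 0 °C to rt
Reagents that add atoms: (methoxymethyl)triphenylphosphonium chloride, COC[P+](c1ccccc1)(c1ccccc1)c1ccccc1.[Cl-]
Why: Wittig methoxymethylenation, as in step 2, adds the carbon of the future arylacetic acid.

Step 14
Reactants: 20 2-(benzyloxy)-5-bromo-1-methoxy-3-(2-methoxyethenyl)benzene
Product: 22 2-[2-(benzyloxy)-5-bromo-3-methoxyphenyl]acetic acid, via arylacetaldehyde 21 (not isolated)
Conditions: 2 M HCl, THF, rt; then NaClO2, NaH2PO4, 2-methyl-2-butene, t-BuOH/H2O, 0 °C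
Reagents that add atoms: water, O; sodium chlorite, [Na+].[O-]Cl=O
Why: Enol ether hydrolysis followed at once by Pinnick oxidation, as in step 3, gives the arylacetic acid without isolating the sensitive arylacetaldehyde.

Step 15
Reactants: 22 2-[2-(benzyloxy)-5-bromo-3-methoxyphenyl]acetic acid; 23 (R)-4-benzyloxazolidin-2-one
Product: 25 (R)-4-benzyl-3-{2-[2-(benzyloxy)-5-bromo-3-methoxyphenyl]acetyl}oxazolidin-2-one, via mixed pivalic anhydride 24 (not isolated)
Conditions: PivCl, Et3N, THF, −20 °C; then 23, LiCl, rt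
Reagents that add atoms: none
Why: Mixed-anhydride N-acylation as in step 4, now with the (R)-auxiliary because the ketol carbon on ring D has the opposite absolute sense to C3 of the dihydrobenzofuran.

Step 16
Reactants: 25 (R)-4-benzyl-3-{2-[2-(benzyloxy)-5-bromo-3-methoxyphenyl]acetyl}oxazolidin-2-one; 26 4-(benzyloxy)-3-methoxybenzaldehyde
Product: 28 (R)-4-benzyl-3-{(2R,3R)-2-[2-(benzyloxy)-5-bromo-3-methoxyphenyl]-3-[4-(benzyloxy)-3-methoxyphenyl]-3-hydroxypropanoyl}oxazolidin-2-one, via Z-boron enolate 27 (not isolated)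
Conditions: Bu2BOTf, i-Pr2NEt, CH2Cl2, 0 °C; then 26, −78 to 0 °C; then pH 7 buffer, MeOH, 30% H2O2, 0 °C
Reagents that add atoms: none
Why: Evans syn aldol reaction through the Z boron enolate 27 and a Zimmerman–Traxler transition state, the mirror image of step 6, which sets the aryl-bearing carbon as 2R (the future S-configured ketol carbon) and the carbinol as 3R.

Step 17
Reactants: 28 (R)-4-benzyl-3-{(2R,3R)-2-[2-(benzyloxy)-5-bromo-3-methoxyphenyl]-3-[4-(benzyloxy)-3-methoxyphenyl]-3-hydroxypropanoyl}oxazolidin-2-one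
Product: 29 (1R,2S)-2-[2-(benzyloxy)-5-bromo-3-methoxyphenyl]-1-[4-(benzyloxy)-3-methoxyphenyl]propane-1,3-diol
Conditions: NaBH4, THF/H2O (4:1), 0 °C to rt
Reagents that add atoms: none
Why: Reductive cleavage of the auxiliary with borohydride, as in step 7, gives the 1,3-diol and recovers the oxazolidinone.

Step 18
Reactants: 29 (1R,2S)-2-[2-(benzyloxy)-5-bromo-3-methoxyphenyl]-1-[4-(benzyloxy)-3-methoxyphenyl]propane-1,3-diol
Product: 30 (4R,5S)-5-[2-(benzyloxy)-5-bromo-3-methoxyphenyl]-4-[4-(benzyloxy)-3-methoxyphenyl]-2,2-dimethyl-1,3-dioxane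
Conditions: Me2C(OMe)2, PPTS (cat.), CH2Cl2, rt
Reagents that add atoms: 2,2-dimethoxypropane, COC(C)(C)OC
Why: Acetonide formation under weak acid catalysis masks both hydroxyls for the organolithium, alkoxide and hydride steps that follow, and the acid should be too weak to ionise the benzylic carbinol.

Step 19
Reactants: 30 (4R,5S)-5-[2-(benzyloxy)-5-bromo-3-methoxyphenyl]-4-[4-(benzyloxy)-3-methoxyphenyl]-2,2-dimethyl-1,3-dioxane
Product: 32 4-(benzyloxy)-3-Diox-5-methoxybenzaldehyde, via aryllithium 31 (not isolated)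
Conditions: n-BuLi, THF, −78 °C; then DMF, −78 to 0 °C; then H2O
Reagents that add atoms: N,N-dimethylformamide, CN(C)C=O
Why: Bromine–lithium exchange at −78 °C followed by formylation with DMF (Bouveault-type aldehyde synthesis) is faster than any benzylic deprotonation and turns the bromide into the aldehyde needed for the Stobbe condensation.

Step 20
Reactants: 32 4-(benzyloxy)-3-Diox-5-methoxybenzaldehyde; 33 dimethyl succinate
Product: 34 (E)-4-ArD-3-(methoxycarbonyl)but-3-enoic acid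
Conditions: NaOMe, MeOH, reflux; then cold 0.5 M HCl to pH 4
Reagents that add atoms: none
Why: Stobbe condensation of the aromatic aldehyde with dimethyl succinate gives, through the paraconic lactone and its E1cB opening, the E arylidene succinic half-ester with the free acid on the methylene arm, as needed to direct the hydrogenation.

Step 21
Reactants: 34 (E)-4-ArD-3-(methoxycarbonyl)but-3-enoic acid
Product: 35 (3R)-4-ArD-3-(methoxycarbonyl)butanoic acid
Conditions: [Rh(cod)((S,S)-Et-DuPhos)]BF4 (1 mol%), H2 (5 bar), NaOMe (10 mol%), MeOH, rt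
Reagents that add atoms: none
Why: Carboxylate-directed rhodium–bisphospholane asymmetric hydrogenation of Stobbe half-esters is an established entry to 2-benzylsuccinates and is expected to set the future lactone C4 as R with the (S,S) ligand (the antipodal ligand would be used should a test run show the opposite sense), while homogeneous rhodium does not cleave benzyl ethers.

Step 22
Reactants: 35 (3R)-4-ArD-3-(methoxycarbonyl)butanoic acid
Product: 37 (4R)-4-(ArD-methyl)dihydrofuran-2(3H)-one, via hydroxy acid 36 (not isolated)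
Conditions: LiOH·H2O (1.0 equiv), MeOH, rt, evaporate; then LiBH4, THF, 0 °C to rt; then cold 0.5 M HCl to pH 3, toluene, 50 °C
Reagents that add atoms: none
Why: Chemoselective borohydride reduction of the methyl ester beside the unreactive lithium carboxylate, followed by lactonisation of hydroxy acid 36 on mild acidification, is the classical route from Stobbe half-esters to β-benzyl butyrolactones and does not touch the stereocentre.

Step 23
Reactants: 37 (4R)-4-(ArD-methyl)dihydrofuran-2(3H)-one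
Product: 39 (4R)-4-(ArD-methyl)-3-methylenedihydrofuran-2(3H)-one, via sodium formyl enolate 38 (not isolated)
Conditions: NaH, HCO2Et, THF, 0 °C to rt; then (CH2O)n, THF, 65 °C
Reagents that add atoms: formaldehyde (from paraformaldehyde), C=O
Why: α-Methylenation of the lactone by Claisen formylation and reaction of the formyl enolate 38 with formaldehyde (hydroxymethylation, formyl transfer to oxygen and loss of formate) is a standard one-pot route to α-methylene butyrolactones and leaves C4 untouched.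

**Union and end game**

Step 24
Reactants: 39 (4R)-4-(ArD-methyl)-3-methylenedihydrofuran-2(3H)-one; 18 {(2S,3R)-2-[4-(benzyloxy)-3-methoxyphenyl]-7-methoxy-5-Bpin-2,3-dihydro-1-benzofuran-3-yl}methanol
Product: 41 (3R,4R)-3-(Bf-methyl)-4-(ArD-methyl)dihydrofuran-2(3H)-one, via cis-lactone 40 (not isolated)
Conditions: [Rh(cod)OH]2 (3 mol%), 1,4-dioxane/H2O (10:1), 60 °C; then concentrate, DBU, toluene, 60 °C
Reagents that add atoms: none
Why: Rhodium-catalysed 1,4-addition of the aryl boronate (Hayashi–Miyaura reaction) to the α-methylene lactone forms the ring C aryl–CH2 bond; protonation of the rhodium enolate on the face away from the C4 substituent should give mainly the cis lactone 40, and DBU then equilibrates C3, the only enolisable centre, to the more stable trans (3R,4R) lactone.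

Step 25
Reactants: 41 (3R,4R)-3-(Bf-methyl)-4-(ArD-methyl)dihydrofuran-2(3H)-one
Product: 42 (3R,4R)-3-(Bf-methyl)-4-{4-(benzyloxy)-3-[(1R,2S)-1-[4-(benzyloxy)-3-methoxyphenyl]-1,3-dihydroxypropan-2-yl]-5-methoxybenzyl}dihydrofuran-2(3H)-one
Conditions: AcOH/THF/H2O (3:1:1), 40 °C
Reagents that add atoms: none
Why: Mild aqueous acetic acid hydrolysis of the acetonide frees the 1,3-diol, the acid being too weak to ionise the benzylic carbinol or the benzylic ether O1–C2 or to open the lactone.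

Step 26
Reactants: 42 (3R,4R)-3-(Bf-methyl)-4-{4-(benzyloxy)-3-[(1R,2S)-1-[4-(benzyloxy)-3-methoxyphenyl]-1,3-dihydroxypropan-2-yl]-5-methoxybenzyl}dihydrofuran-2(3H)-one
Product: 43 (3R,4R)-3-(Bf-methyl)-4-{4-(benzyloxy)-3-[(2S)-1-[4-(benzyloxy)-3-methoxyphenyl]-3-hydroxy-1-oxopropan-2-yl]-5-methoxybenzyl}dihydrofuran-2(3H)-one
Conditions: activated MnO2 (excess), CH2Cl2, rt
Reagents that add atoms: none
Why: Activated MnO2 oxidises benzylic alcohols but not saturated primary alcohols (chemoselective benzylic oxidation), so only the ring A carbinol becomes the ketone, and the neutral heterogeneous medium should keep the new α-aryl ketone centre from enolising.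

Step 27
Reactants: 43 (3R,4R)-3-(Bf-methyl)-4-{4-(benzyloxy)-3-[(2S)-1-[4-(benzyloxy)-3-methoxyphenyl]-3-hydroxy-1-oxopropan-2-yl]-5-methoxybenzyl}dihydrofuran-2(3H)-one
Product: 44 (3R,4R)-3-{[(2S,3R)-2-(4-hydroxy-3-methoxyphenyl)-3-(hydroxymethyl)-7-methoxy-2,3-dihydro-1-benzofuran-5-yl]methyl}-4-{4-hydroxy-3-[(2S)-3-hydroxy-1-(4-hydroxy-3-methoxyphenyl)-1-oxopropan-2-yl]-5-methoxybenzyl}dihydrofuran-2(3H)-one (CNP0111438.1)
Conditions: H2 (1 atm), Pd/C (10 wt%), EtOAc/EtOH, rt
Reagents that add atoms: none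
Why: Hydrogenolysis of the three aryl benzyl ethers over Pd/C under neutral conditions should be fast compared with reduction of the aryl ketone or cleavage of the benzylic ether O1–C2 if stopped at the calculated hydrogen uptake, and uses no acid or base that could epimerise the ketol carbon or the lactone.

**Compound list**

1 | 5-bromo-2-hydroxy-3-methoxybenzaldehyde | COc1cc(Br)cc(C=O)c1O | starting material
2 | 5-bromo-3-methoxy-2-(TBS-oxy)benzaldehyde | COc1cc(Br)cc(C=O)c1O[Si](C)(C)C(C)(C)C | intermediate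
3 | tert-butyl[4-bromo-2-methoxy-6-(2-methoxyethenyl)phenoxy]dimethylsilane (E/Z mixture) | COC=Cc1cc(Br)cc(OC)c1O[Si](C)(C)C(C)(C)C | intermediate
4 | 2-[5-bromo-3-methoxy-2-(TBS-oxy)phenyl]acetaldehyde (not isolated) | O=CCc1cc(Br)cc(OC)c1O[Si](C)(C)C(C)(C)C | intermediate
5 | 2-[5-bromo-3-methoxy-2-(TBS-oxy)phenyl]acetic acid | OC(=O)Cc1cc(Br)cc(OC)c1O[Si](C)(C)C(C)(C)C | intermediate
6 | (S)-4-benzyloxazolidin-2-one | O=C1N[C@@H](Cc2ccccc2)CO1 | starting material
7 | mixed anhydride of 5 with pivalic acid (not isolated) | CC(C)(C)C(=O)OC(=O)Cc1cc(Br)cc(OC)c1O[Si](C)(C)C(C)(C)C | intermediate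
8 | (S)-4-benzyl-3-{2-[5-bromo-3-methoxy-2-(TBS-oxy)phenyl]acetyl}oxazolidin-2-one | O=C(Cc1cc(Br)cc(OC)c1O[Si](C)(C)C(C)(C)C)N1[C@@H](Cc2ccccc2)COC1=O | intermediate
9 | vanillin (4-hydroxy-3-methoxybenzaldehyde) | COc1cc(C=O)ccc1O | starting material
10 | 3-methoxy-4-(TBS-oxy)benzaldehyde | COc1cc(C=O)ccc1O[Si](C)(C)C(C)(C)C | intermediate
11 | Z dibutylboron enolate of 8 (not isolated) | CCCCB(CCCC)O\C(N1[C@@H](Cc2ccccc2)COC1=O)=C/c1cc(Br)cc(OC)c1O[Si](C)(C)C(C)(C)C | intermediate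
12 | (S)-4-benzyl-3-{(2S,3S)-2-[5-bromo-3-methoxy-2-(TBS-oxy)phenyl]-3-hydroxy-3-[3-methoxy-4-(TBS-oxy)phenyl]propanoyl}oxazolidin-2-one | O=C([C@@H](c1cc(Br)cc(OC)c1O[Si](C)(C)C(C)(C)C)[C@H](O)c1ccc(O[Si](C)(C)C(C)(C)C)c(OC)c1)N1[C@@H](Cc2ccccc2)COC1=O | intermediate
13 | (1S,2R)-2-[5-bromo-3-methoxy-2-(TBS-oxy)phenyl]-1-[3-methoxy-4-(TBS-oxy)phenyl]propane-1,3-diol | OC[C@@H](c1cc(Br)cc(OC)c1O[Si](C)(C)C(C)(C)C)[C@H](O)c1ccc(O[Si](C)(C)C(C)(C)C)c(OC)c1 | intermediate
14 | (1S,2R)-2-(5-bromo-2-hydroxy-3-methoxyphenyl)-1-(4-hydroxy-3-methoxyphenyl)propane-1,3-diol | OC[C@@H](c1cc(Br)cc(OC)c1O)[C@H](O)c1ccc(O)c(OC)c1 | intermediate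
15 | 4-[(2R)-2-(5-bromo-2-hydroxy-3-methoxyphenyl)-3-hydroxypropylidene]-2-methoxycyclohexa-2,5-dien-1-one (para-quinone methide, not isolated) | OC[C@@H](c1cc(Br)cc(OC)c1O)C=C1C=CC(=O)C(OC)=C1 | intermediate
16 | 4-[(2S,3R)-5-bromo-3-(hydroxymethyl)-7-methoxy-2,3-dihydro-1-benzofuran-2-yl]-2-methoxyphenol | Brc1cc(OC)c2c(c1)[C@H](CO)[C@@H](c1ccc(O)c(OC)c1)O2 | intermediate
17 | {(2S,3R)-2-[4-(benzyloxy)-3-methoxyphenyl]-5-bromo-7-methoxy-2,3-dihydro-1-benzofuran-3-yl}methanol | Brc1cc(OC)c2c(c1)[C@H](CO)[C@@H](c1ccc(OCc3ccccc3)c(OC)c1)O2 | intermediate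
18 | {(2S,3R)-2-[4-(benzyloxy)-3-methoxyphenyl]-7-methoxy-5-Bpin-2,3-dihydro-1-benzofuran-3-yl}methanol | CC1(C)OB(OC1(C)C)c1cc(OC)c2c(c1)[C@H](CO)[C@@H](c1ccc(OCc3ccccc3)c(OC)c1)O2 | intermediate
19 | 2-(benzyloxy)-5-bromo-3-methoxybenzaldehyde | COc1cc(Br)cc(C=O)c1OCc1ccccc1 | intermediate
20 | 2-(benzyloxy)-5-bromo-1-methoxy-3-(2-methoxyethenyl)benzene (E/Z mixture) | COC=Cc1cc(Br)cc(OC)c1OCc1ccccc1 | intermediate
21 | 2-[2-(benzyloxy)-5-bromo-3-methoxyphenyl]acetaldehyde (not isolated) | O=CCc1cc(Br)cc(OC)c1OCc1ccccc1 | intermediate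
22 | 2-[2-(benzyloxy)-5-bromo-3-methoxyphenyl]acetic acid | OC(=O)Cc1cc(Br)cc(OC)c1OCc1ccccc1 | intermediate
23 | (R)-4-benzyloxazolidin-2-one | O=C1N[C@H](Cc2ccccc2)CO1 | starting material
24 | mixed anhydride of 22 with pivalic acid (not isolated) | CC(C)(C)C(=O)OC(=O)Cc1cc(Br)cc(OC)c1OCc1ccccc1 | intermediate
25 | (R)-4-benzyl-3-{2-[2-(benzyloxy)-5-bromo-3-methoxyphenyl]acetyl}oxazolidin-2-one | O=C(Cc1cc(Br)cc(OC)c1OCc1ccccc1)N1[C@H](Cc2ccccc2)COC1=O | intermediate
26 | 4-(benzyloxy)-3-methoxybenzaldehyde | COc1cc(C=O)ccc1OCc1ccccc1 | starting material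
27 | Z dibutylboron enolate of 25 (not isolated) | CCCCB(CCCC)O\C(N1[C@H](Cc2ccccc2)COC1=O)=C/c1cc(Br)cc(OC)c1OCc1ccccc1 | intermediate
28 | (R)-4-benzyl-3-{(2R,3R)-2-[2-(benzyloxy)-5-bromo-3-methoxyphenyl]-3-[4-(benzyloxy)-3-methoxyphenyl]-3-hydroxypropanoyl}oxazolidin-2-one | O=C([C@H](c1cc(Br)cc(OC)c1OCc1ccccc1)[C@@H](O)c1ccc(OCc2ccccc2)c(OC)c1)N1[C@H](Cc2ccccc2)COC1=O | intermediate
29 | (1R,2S)-2-[2-(benzyloxy)-5-bromo-3-methoxyphenyl]-1-[4-(benzyloxy)-3-methoxyphenyl]propane-1,3-diol | OC[C@H](c1cc(Br)cc(OC)c1OCc1ccccc1)[C@@H](O)c1ccc(OCc2ccccc2)c(OC)c1 | intermediate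
30 | (4R,5S)-5-[2-(benzyloxy)-5-bromo-3-methoxyphenyl]-4-[4-(benzyloxy)-3-methoxyphenyl]-2,2-dimethyl-1,3-dioxane | CC1(C)OC[C@H](c2cc(Br)cc(OC)c2OCc2ccccc2)[C@H](c2ccc(OCc3ccccc3)c(OC)c2)O1 | intermediate
31 | aryllithium from 30, lithium in place of bromine (not isolated) | CC1(C)OC[C@H](c2cc([Li])cc(OC)c2OCc2ccccc2)[C@H](c2ccc(OCc3ccccc3)c(OC)c2)O1 | intermediate
32 | 4-(benzyloxy)-3-Diox-5-methoxybenzaldehyde | CC1(C)OC[C@H](c2cc(C=O)cc(OC)c2OCc2ccccc2)[C@H](c2ccc(OCc3ccccc3)c(OC)c2)O1 | intermediate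
33 | dimethyl succinate | COC(=O)CCC(=O)OC | starting material
34 | (E)-4-ArD-3-(methoxycarbonyl)but-3-enoic acid | CC1(C)OC[C@H](c2cc(/C=C(\CC(=O)O)C(=O)OC)cc(OC)c2OCc2ccccc2)[C@H](c2ccc(OCc3ccccc3)c(OC)c2)O1 | intermediate
35 | (3R)-4-ArD-3-(methoxycarbonyl)butanoic acid | CC1(C)OC[C@H](c2cc(C[C@H](CC(=O)O)C(=O)OC)cc(OC)c2OCc2ccccc2)[C@H](c2ccc(OCc3ccccc3)c(OC)c2)O1 | intermediate
36 | (3R)-4-ArD-3-(hydroxymethyl)butanoic acid (not isolated) | CC1(C)OC[C@H](c2cc(C[C@@H](CO)CC(=O)O)cc(OC)c2OCc2ccccc2)[C@H](c2ccc(OCc3ccccc3)c(OC)c2)O1 | intermediate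
37 | (4R)-4-(ArD-methyl)dihydrofuran-2(3H)-one | CC1(C)OC[C@H](c2cc(C[C@H]3COC(=O)C3)cc(OC)c2OCc2ccccc2)[C@H](c2ccc(OCc3ccccc3)c(OC)c2)O1 | intermediate
38 | sodium enolate of (4R)-4-(ArD-methyl)-2-oxotetrahydrofuran-3-carbaldehyde (not isolated) | CC1(C)OC[C@H](c2cc(C[C@H]3COC(=O)C3=C[O-])cc(OC)c2OCc2ccccc2)[C@H](c2ccc(OCc3ccccc3)c(OC)c2)O1.[Na+] | intermediate
39 | (4R)-4-(ArD-methyl)-3-methylenedihydrofuran-2(3H)-one | CC1(C)OC[C@H](c2cc(C[C@H]3COC(=O)C3=C)cc(OC)c2OCc2ccccc2)[C@H](c2ccc(OCc3ccccc3)c(OC)c2)O1 | intermediate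
40 | (3S,4R)-3-(Bf-methyl)-4-(ArD-methyl)dihydrofuran-2(3H)-one, cis lactone (not isolated) | CC1(C)OC[C@H](c2cc(C[C@H]3COC(=O)[C@H]3Cc3cc(OC)c4c(c3)[C@H](CO)[C@@H](c3ccc(OCc5ccccc5)c(OC)c3)O4)cc(OC)c2OCc2ccccc2)[C@H](c2ccc(OCc3ccccc3)c(OC)c2)O1 | intermediate
41 | (3R,4R)-3-(Bf-methyl)-4-(ArD-methyl)dihydrofuran-2(3H)-one, trans lactone | CC1(C)OC[C@H](c2cc(C[C@H]3COC(=O)[C@@H]3Cc3cc(OC)c4c(c3)[C@H](CO)[C@@H](c3ccc(OCc5ccccc5)c(OC)c3)O4)cc(OC)c2OCc2ccccc2)[C@H](c2ccc(OCc3ccccc3)c(OC)c2)O1 | intermediate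
42 | (3R,4R)-3-(Bf-methyl)-4-{4-(benzyloxy)-3-[(1R,2S)-1-[4-(benzyloxy)-3-methoxyphenyl]-1,3-dihydroxypropan-2-yl]-5-methoxybenzyl}dihydrofuran-2(3H)-one | OC[C@H](c1cc(C[C@H]2COC(=O)[C@@H]2Cc2cc(OC)c3c(c2)[C@H](CO)[C@@H](c2ccc(OCc4ccccc4)c(OC)c2)O3)cc(OC)c1OCc1ccccc1)[C@@H](O)c1ccc(OCc2ccccc2)c(OC)c1 | intermediate
43 | (3R,4R)-3-(Bf-methyl)-4-{4-(benzyloxy)-3-[(2S)-1-[4-(benzyloxy)-3-methoxyphenyl]-3-hydroxy-1-oxopropan-2-yl]-5-methoxybenzyl}dihydrofuran-2(3H)-one | OC[C@H](c1cc(C[C@H]2COC(=O)[C@@H]2Cc2cc(OC)c3c(c2)[C@H](CO)[C@@H](c2ccc(OCc4ccccc4)c(OC)c2)O3)cc(OC)c1OCc1ccccc1)C(=O)c1ccc(OCc2ccccc2)c(OC)c1 | intermediate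
44 | (3R,4R)-3-{[(2S,3R)-2-(4-hydroxy-3-methoxyphenyl)-3-(hydroxymethyl)-7-methoxy-2,3-dihydro-1-benzofuran-5-yl]methyl}-4-{4-hydroxy-3-[(2S)-3-hydroxy-1-(4-hydroxy-3-methoxyphenyl)-1-oxopropan-2-yl]-5-methoxybenzyl}dihydrofuran-2(3H)-one | COc1cc(C(=O)[C@H](CO)c2cc(C[C@H]3COC(=O)[C@@H]3Cc3cc(OC)c4c(c3)[C@H](CO)[C@@H](c3ccc(O)c(OC)c3)O4)cc(OC)c2O)ccc1O | target

**Step count**

Total: 27 steps. Longest linear sequence: 16 steps (steps 12–27, from 1 to 44).

**Steps most likely to fail, with fallbacks**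

Step 24. Protodeboronation of the electron-rich boronate may outrun transmetalation and insertion into the hindered 1,1-disubstituted acceptor, and the base equilibration may stop short of complete cis-to-trans conversion. The fallback replaces the conjugate arylation by a classical lactone enolate alkylation; it sets out from 17 (with 37 as the coupling partner) and returns to the route at 41. Alcohol 17 is silylated (TBSCl, imidazole, DMF) to tert-butyl({(2S,3R)-2-[4-(benzyloxy)-3-methoxyphenyl]-5-bromo-7-methoxy-2,3-dihydro-1-benzofuran-3-yl}methoxy)dimethylsilane F1. Bromine–lithium exchange (n-BuLi, THF, −78 °C) and DMF give the 5-carbaldehyde F2, NaBH4 in MeOH gives the 5-(hydroxymethyl) compound F3, and CBr4/PPh3 in CH2Cl2 gives the 5-(bromomethyl) compound F4. Lactone 37 is deprotonated with LiN(SiMe3)2 (THF, −78 °C) to its lithium enolate F5, which is alkylated by F4 on the face anti to the C4 substituent to give the trans lactone, the TBS ether of 41, F6. Bu4NF in THF removes the silyl group and gives 41.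

Step 26. Oxidation of the hindered secondary carbinol may be slow, and on long contact the primary alcohols may start to oxidise or the β-hydroxy ketone may lose formaldehyde by retro-aldol cleavage. The fallback removes the need for chemoselectivity; it sets out from 42 and returns at 43. Both primary hydroxyls of 42 are silylated (TBSCl 2.2 equiv, imidazole, CH2Cl2, 0 °C) to give the bis(TBS) ether of 42, F7. Dess–Martin periodinane with NaHCO3 in CH2Cl2 oxidises the only free hydroxyl to give the bis(TBS) ether of 43, F8. HF·pyridine in THF/pyridine at 0 °C removes both silyl groups and gives 43.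

Step 7. Under the basic hydride conditions the β-hydroxy imide may fragment by retro-aldol reaction before the imide is reduced, the more so if the para silyl ether on ring E is lost and a phenoxide pushes the cleavage (the benzyl-protected twin, step 17, lacks this trigger). The fallback blocks the aldol hydroxyl first; it sets out from 12 and returns at 14. Compound 12 is silylated (TBSOTf, 2,6-lutidine, CH2Cl2, −78 °C) to the TBS ether of 12, F9. LiBH4 (THF, 1 equiv MeOH, 0 °C) cleaves the auxiliary and gives (2R,3S)-2-[5-bromo-3-methoxy-2-(TBS-oxy)phenyl]-3-[3-methoxy-4-(TBS-oxy)phenyl]-3-(TBS-oxy)propan-1-ol F10. Bu4NF/AcOH in THF removes all three silyl groups and gives 14.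

**Further compounds**

F1 | step 24 | tert-butyl({(2S,3R)-2-[4-(benzyloxy)-3-methoxyphenyl]-5-bromo-7-methoxy-2,3-dihydro-1-benzofuran-3-yl}methoxy)dimethylsilane | Brc1cc(OC)c2c(c1)[C@H](CO[Si](C)(C)C(C)(C)C)[C@@H](c1ccc(OCc3ccccc3)c(OC)c1)O2
F2 | step 24 | (2S,3R)-2-[4-(benzyloxy)-3-methoxyphenyl]-7-methoxy-3-[(TBS-oxy)methyl]-2,3-dihydro-1-benzofuran-5-carbaldehyde | O=Cc1cc(OC)c2c(c1)[C@H](CO[Si](C)(C)C(C)(C)C)[C@@H](c1ccc(OCc3ccccc3)c(OC)c1)O2
F3 | step 24 | {(2S,3R)-2-[4-(benzyloxy)-3-methoxyphenyl]-7-methoxy-3-[(TBS-oxy)methyl]-2,3-dihydro-1-benzofuran-5-yl}methanol | OCc1cc(OC)c2c(c1)[C@H](CO[Si](C)(C)C(C)(C)C)[C@@H](c1ccc(OCc3ccccc3)c(OC)c1)O2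
F4 | step 24 | tert-butyl({(2S,3R)-2-[4-(benzyloxy)-3-methoxyphenyl]-5-(bromomethyl)-7-methoxy-2,3-dihydro-1-benzofuran-3-yl}methoxy)dimethylsilane | BrCc1cc(OC)c2c(c1)[C@H](CO[Si](C)(C)C(C)(C)C)[C@@H](c1ccc(OCc3ccccc3)c(OC)c1)O2
F5 | step 24 | lithium enolate of 37 | CC1(C)OC[C@H](c2cc(C[C@H]3COC([O-])=C3)cc(OC)c2OCc2ccccc2)[C@H](c2ccc(OCc3ccccc3)c(OC)c2)O1.[Li+]
F6 | step 24 | TBS ether of 41 at the benzofuran hydroxymethyl group, trans (3R,4R) lactone | CC1(C)OC[C@H](c2cc(C[C@H]3COC(=O)[C@@H]3Cc3cc(OC)c4c(c3)[C@H](CO[Si](C)(C)C(C)(C)C)[C@@H](c3ccc(OCc5ccccc5)c(OC)c3)O4)cc(OC)c2OCc2ccccc2)[C@H](c2ccc(OCc3ccccc3)c(OC)c2)O1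
F7 | step 26 | bis(TBS) ether of 42 at both primary hydroxyls | CC(C)(C)[Si](C)(C)OC[C@H](c1cc(C[C@H]2COC(=O)[C@@H]2Cc2cc(OC)c3c(c2)[C@H](CO[Si](C)(C)C(C)(C)C)[C@@H](c2ccc(OCc4ccccc4)c(OC)c2)O3)cc(OC)c1OCc1ccccc1)[C@@H](O)c1ccc(OCc2ccccc2)c(OC)c1
F8 | step 26 | bis(TBS) ether of 43 at both primary hydroxyls | CC(C)(C)[Si](C)(C)OC[C@H](c1cc(C[C@H]2COC(=O)[C@@H]2Cc2cc(OC)c3c(c2)[C@H](CO[Si](C)(C)C(C)(C)C)[C@@H](c2ccc(OCc4ccccc4)c(OC)c2)O3)cc(OC)c1OCc1ccccc1)C(=O)c1ccc(OCc2ccccc2)c(OC)c1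
F9 | step 7 | (S)-4-benzyl-3-{(2S,3S)-2-[5-bromo-3-methoxy-2-(TBS-oxy)phenyl]-3-[3-methoxy-4-(TBS-oxy)phenyl]-3-(TBS-oxy)propanoyl}oxazolidin-2-one | O=C([C@@H](c1cc(Br)cc(OC)c1O[Si](C)(C)C(C)(C)C)[C@H](O[Si](C)(C)C(C)(C)C)c1ccc(O[Si](C)(C)C(C)(C)C)c(OC)c1)N1[C@@H](Cc2ccccc2)COC1=O
F10 | step 7 | (2R,3S)-2-[5-bromo-3-methoxy-2-(TBS-oxy)phenyl]-3-[3-methoxy-4-(TBS-oxy)phenyl]-3-(TBS-oxy)propan-1-ol | OC[C@@H](c1cc(Br)cc(OC)c1O[Si](C)(C)C(C)(C)C)[C@H](O[Si](C)(C)C(C)(C)C)c1ccc(O[Si](C)(C)C(C)(C)C)c(OC)c1
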